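**Retrosynthetic overview**
- The (R)-lactol is fixed last, by crystallisation-induced asymmetric transformation of the epimerising hemiacetal; the fumarate half-ester is put on salazinic acid through its ortho-quinone methide.
- Salazinic acid comes from a diaryl ether hydroxy acid by lactonisation, which closes the seven-membered depsidone ring (the last ring formed).
- Key C–C disconnection: the ring B aryl–CH(lactol) bond, made by adding formaldehyde dimethylhydrazone (a neutral formyl-anion equivalent) to a carbomethoxy-para-quinone; the hydroquinone formed is O-arylated in the same flask by a ring A fluoroarene (SNAr).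
- The quinone comes from methyl 2,4,5-trimethoxybenzoate; the ring A fluoroarene from 3,5-difluorotoluene; the benzylic CH2OH from phenoxide hydroxymethylation.
- Ring order: rings A and B are bought as benzenes; the hydroxyphthalide ring closes first (on unmasking the formyl group next to the ring B carboxyl), the depsidone lactone second.

Assumption: the lactol carbon epimerises in solution through the ring-opened formyl acid, so it is fixed only in the last step and the product is then handled cold, as a solid, away from base.

**Route**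

Step 1
Reactants: 1 3,5-difluorotoluene
Product: 6 tert-butyl 2,4-difluoro-3-formyl-6-methylbenzoate, via aryllithium 2 (not isolated), via lithium hemiaminal alkoxide 3 (not isolated), via ring-lithiated hemiaminal alkoxide 4 (not isolated), via ester hemiaminal alkoxide 5 (not isolated)
Conditions: n-BuLi (1.05 equiv), THF, −78 °C; DMF (1.1 equiv), −78 °C; s-BuLi (1.2 equiv), −78 °C; Boc2O (1.5 equiv), −78 → −20 °C; 1 M HCl, 0 °C
Reagents that add atoms: N,N-dimethylformamide CN(C)C=O; di-tert-butyl dicarbonate CC(C)(C)OC(=O)OC(=O)OC(C)(C)C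
Why: Two directed ortho-metalations in one flask: n-BuLi removes the most acidic proton (between the two fluorines), DMF traps the aryllithium as a lithium hemiaminal that masks the aldehyde, s-BuLi then removes the only remaining kind of ring proton (ortho to fluorine; both are equivalent, so there is no regiochemical issue) and Boc2O acylates that aryllithium to the tert-butyl ester; no stereocenter is formed.

Step 2
Reactants: 6 tert-butyl 2,4-difluoro-3-formyl-6-methylbenzoate
Product: 7 tert-butyl 2-fluoro-3-formyl-4-methoxy-6-methylbenzoate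
Conditions: NaOMe (1.05 equiv), MeOH/THF 1:4, −20 → 0 °C
Reagents that add atoms: sodium methoxide [Na+].[O-]C
Why: Nucleophilic aromatic substitution (addition–elimination) in which methoxide takes the fluoride that is ortho to the aldehyde, para to the ester and open on one side, while the fluoride wedged between the aldehyde and the bulky tert-butyl ester is left for the diaryl ether step; no stereocenter.

Step 3
Reactants: 8 methyl 2,4,5-trimethoxybenzoate
Product: 9 methyl 4-methoxy-3,6-dioxocyclohexa-1,4-diene-1-carboxylate
Conditions: (NH4)2Ce(NO3)6 (2.5 equiv), MeCN/H2O 2:1, 0 °C, 20 min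
Reagents that add atoms: water O
Why: Oxidative demethylation of a para-dimethoxyarene by tetravalent cerium gives the para-quinone across the 2- and 5-methoxy groups and keeps the 4-methoxy group as a vinylogous ester; no stereocenter.

Step 4
Reactants: 9 methyl 4-methoxy-3,6-dioxocyclohexa-1,4-diene-1-carboxylate, 10 formaldehyde N,N-dimethylhydrazone, 7 tert-butyl 2-fluoro-3-formyl-4-methoxy-6-methylbenzoate
Product: 12 methyl 3-[2-(tert-butoxycarbonyl)-6-formyl-5-methoxy-3-methylphenoxy]-2-[(E)-(2,2-dimethylhydrazinylidene)methyl]-6-hydroxy-4-methoxybenzoate, via hydroquinone hydrazone 11 (not isolated)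
Conditions: 9 added slowly to 10 (1.2 equiv), MeCN, 0 → 23 °C, Ar; then 7 (1.0 equiv), K2CO3 (2.5 equiv), degassed DMF, 55 °C
Reagents that add atoms: none
Why: Proposed new method: hydrazone 10 is a neutral formyl-anion equivalent (an aza-enamine, nucleophilic at the methylene carbon) and should add in Michael fashion to the only activated C–H position of 9, the carbon beta to both the ester and a ring carbonyl, after which proton shifts restore the hydrazone and aromatise to hydroquinone 11, whose phenol next to the new carbon (the other one is tied up in a salicylate hydrogen bond) then displaces the fluoride of 7, activated by ortho-formyl and ortho-ester groups, in an SNAr reaction; the closest known reaction types are the uncatalysed conjugate additions of formaldehyde dialkylhydrazones to nitroalkenes and alkylidene malonates, the additions of aldehyde dimethylhydrazones to quinones and the selective 5-O-functionalisation of gentisate esters, and no stereocenter is formed.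

Step 5
Reactants: 12 methyl 3-[2-(tert-butoxycarbonyl)-6-formyl-5-methoxy-3-methylphenoxy]-2-[(E)-(2,2-dimethylhydrazinylidene)methyl]-6-hydroxy-4-methoxybenzoate
Product: 13 methyl 3-[2-(tert-butoxycarbonyl)-6-formyl-5-methoxy-3-methylphenoxy]-2-[(E)-(2,2-dimethylhydrazinylidene)methyl]-6-hydroxy-5-(hydroxymethyl)-4-methoxybenzoate
Conditions: 37% aq. CH2O (6 equiv), NaOH (0.3 equiv), THF/H2O 1:1, 40 °C, Ar; pH 5 buffer
Reagents that add atoms: formaldehyde C=O
Why: Base-catalysed ortho-hydroxymethylation of a phenoxide with formaldehyde (Lederer–Manasse reaction): ring B holds the only free phenol and its single unsubstituted carbon is ortho to it, whereas ring A has no phenoxide and is deactivated, so the CH2OH group can only enter at the required position; no stereocenter.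

Step 6
Reactants: 13 methyl 3-[2-(tert-butoxycarbonyl)-6-formyl-5-methoxy-3-methylphenoxy]-2-[(E)-(2,2-dimethylhydrazinylidene)methyl]-6-hydroxy-5-(hydroxymethyl)-4-methoxybenzoate
Product: 16 3-formyl-4-hydroxy-6-methyl-2-{[3,5,7-trihydroxy-6-(hydroxymethyl)-1-oxo-1,3-dihydro-2-benzofuran-4-yl]oxy}benzoic acid, via benzylic bromide 14 (not isolated), via hydrazone diacid 15 (not isolated)
Conditions: BBr3 (12 equiv), CH2Cl2, −78 → 23 °C, 12 h; then THF/H2O 1:1, 0 → 40 °C, 3 h
Reagents that add atoms: water O
Why: Global dealkylation with BBr3 (two aryl methyl ethers, the methyl and tert-butyl esters, benzylic alcohol to bromide) followed by aqueous acid, which hydrolyses the benzylic bromide back to the alcohol and the hydrazone to the aldehyde, whereupon the ortho-formyl benzoic acid closes spontaneously to the hydroxyphthalide; the lactol carbon is created here as a freely interconverting pair of epimers.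

Step 7
Reactants: 16 3-formyl-4-hydroxy-6-methyl-2-{[3,5,7-trihydroxy-6-(hydroxymethyl)-1-oxo-1,3-dihydro-2-benzofuran-4-yl]oxy}benzoic acid
Product: 18 salazinic acid (both lactol epimers), via O-acylisourea 17 (not isolated)
Conditions: DCC (1.2 equiv), THF (0.005 M), 0 → 23 °C
Reagents that add atoms: none
Why: Carbodiimide-mediated lactonisation of the hindered ring A acid onto the neighbouring ring B phenol, the classical depsidone ring closure, favoured over the other hydroxyl groups because only that phenol can close a seven-membered ring; the lactol stays an epimer mixture.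

Step 8
Reactants: 18 salazinic acid (both lactol epimers), 19 fumaric acid
Product: 21 (2E)-4-[(11-formyl-1,4,10-trihydroxy-8-methyl-3,7-dioxo-1,3-dihydro-7H-isobenzofuro[4,5-b][1,4]benzodioxepin-5-yl)methoxy]-4-oxobut-2-enoic acid (both lactol epimers), via ortho-quinone methide 20 (not isolated)
Conditions: 19 (15 equiv), 1,4-dioxane/DMF 5:1, 95 °C
Reagents that add atoms: none
Why: Thermal loss of water from the ortho-hydroxybenzylic alcohol gives an ortho-quinone methide that is captured at the methylene carbon by a carboxyl group of fumaric acid (conjugate 1,4-addition), the same benzylic solvolysis by which salazinic and protocetraric acids form ethers in hot alcohols, and the large excess of diacid keeps the product at the monoester; the lactol stays an epimer mixture.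

Step 9
Reactants: 21 (2E)-4-[(11-formyl-1,4,10-trihydroxy-8-methyl-3,7-dioxo-1,3-dihydro-7H-isobenzofuro[4,5-b][1,4]benzodioxepin-5-yl)methoxy]-4-oxobut-2-enoic acid (both lactol epimers), 22 N,N-dimethyl-1-phenylethylamine
Product: 24 (2E)-4-{[(1R)-11-formyl-1,4,10-trihydroxy-8-methyl-3,7-dioxo-1,3-dihydro-7H-isobenzofuro[4,5-b][1,4]benzodioxepin-5-yl]methoxy}-4-oxobut-2-enoic acid, via ammonium salt 23 (not isolated)
Conditions: the appropriate enantiomer of 22 (1.0 equiv), MeCN/EtOAc, 25 → 5 °C, slow evaporation to dryness; then EtOAc/1 M HCl, 0 °C, 5 min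
Reagents that add atoms: none
Why: Crystallisation-induced asymmetric transformation: the amine forms a salt with the fumarate carboxyl group and catalyses lactol epimerisation through the ring-opened formyl acid while one diastereomeric salt crystallises, so the whole sample is funnelled into the salt of the (R)-lactol (which amine enantiomer does this must be settled by experiment), and a short cold acid wash frees 24 without time for epimerisation.

**Compound list**

1 | 3,5-difluorotoluene | Cc1cc(F)cc(F)c1 | starting material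
2 | (2,6-difluoro-4-methylphenyl)lithium | Cc1cc(F)c([Li])c(F)c1 | intermediate
3 | lithium (2,6-difluoro-4-methylphenyl)(dimethylamino)methanolate | Cc1cc(F)c(C(O[Li])N(C)C)c(F)c1 | intermediate
4 | lithium (2,6-difluoro-3-lithio-4-methylphenyl)(dimethylamino)methanolate | Cc1cc(F)c(C(O[Li])N(C)C)c(F)c1[Li] | intermediate
5 | lithium [3-(tert-butoxycarbonyl)-2,6-difluoro-4-methylphenyl](dimethylamino)methanolate | Cc1cc(F)c(C(O[Li])N(C)C)c(F)c1C(=O)OC(C)(C)C | intermediate
6 | tert-butyl 2,4-difluoro-3-formyl-6-methylbenzoate | Cc1cc(F)c(C=O)c(F)c1C(=O)OC(C)(C)C | intermediate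
7 | tert-butyl 2-fluoro-3-formyl-4-methoxy-6-methylbenzoate | Cc1cc(OC)c(C=O)c(F)c1C(=O)OC(C)(C)C | intermediate
8 | methyl 2,4,5-trimethoxybenzoate | COC(=O)c1cc(OC)c(OC)cc1OC | starting material
9 | methyl 4-methoxy-3,6-dioxocyclohexa-1,4-diene-1-carboxylate | COC(=O)C1=CC(=O)C(OC)=CC1=O | intermediate
10 | formaldehyde N,N-dimethylhydrazone | C=NN(C)C | starting material
11 | methyl 2-[(E)-(2,2-dimethylhydrazinylidene)methyl]-3,6-dihydroxy-4-methoxybenzoate | COC(=O)c1c(O)cc(OC)c(O)c1/C=N/N(C)C | intermediate
12 | methyl 3-[2-(tert-butoxycarbonyl)-6-formyl-5-methoxy-3-methylphenoxy]-2-[(E)-(2,2-dimethylhydrazinylidene)methyl]-6-hydroxy-4-methoxybenzoate | COC(=O)c1c(O)cc(OC)c(Oc2c(C=O)c(OC)cc(C)c2C(=O)OC(C)(C)C)c1/C=N/N(C)C | intermediate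
13 | methyl 3-[2-(tert-butoxycarbonyl)-6-formyl-5-methoxy-3-methylphenoxy]-2-[(E)-(2,2-dimethylhydrazinylidene)methyl]-6-hydroxy-5-(hydroxymethyl)-4-methoxybenzoate | COC(=O)c1c(O)c(CO)c(OC)c(Oc2c(C=O)c(OC)cc(C)c2C(=O)OC(C)(C)C)c1/C=N/N(C)C | intermediate
14 | 2-[3-(bromomethyl)-5-carboxy-6-[(E)-(2,2-dimethylhydrazinylidene)methyl]-2,4-dihydroxyphenoxy]-3-formyl-4-hydroxy-6-methylbenzoic acid (drawn free of boron) | Cc1cc(O)c(C=O)c(Oc2c(O)c(CBr)c(O)c(C(=O)O)c2/C=N/N(C)C)c1C(=O)O | intermediate
15 | 2-[5-carboxy-6-[(E)-(2,2-dimethylhydrazinylidene)methyl]-2,4-dihydroxy-3-(hydroxymethyl)phenoxy]-3-formyl-4-hydroxy-6-methylbenzoic acid | Cc1cc(O)c(C=O)c(Oc2c(O)c(CO)c(O)c(C(=O)O)c2/C=N/N(C)C)c1C(=O)O | intermediate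
16 | 3-formyl-4-hydroxy-6-methyl-2-{[3,5,7-trihydroxy-6-(hydroxymethyl)-1-oxo-1,3-dihydro-2-benzofuran-4-yl]oxy}benzoic acid (both lactol epimers) | Cc1cc(O)c(C=O)c(Oc2c(O)c(CO)c(O)c3C(=O)OC(O)c23)c1C(=O)O | intermediate
17 | N,N'-dicyclohexyl-O-acylisourea of 16 (acyl group = the ring A carboxyl) | Cc1cc(O)c(C=O)c(Oc2c(O)c(CO)c(O)c3C(=O)OC(O)c23)c1C(=O)OC(=NC1CCCCC1)NC1CCCCC1 | intermediate
18 | salazinic acid, 1,4,10-trihydroxy-5-(hydroxymethyl)-8-methyl-3,7-dioxo-1,3-dihydro-7H-isobenzofuro[4,5-b][1,4]benzodioxepin-11-carbaldehyde (both lactol epimers) | Cc1cc(O)c(C=O)c2c1C(=O)Oc1c(CO)c(O)c3c(c1O2)C(O)OC3=O | intermediate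
19 | fumaric acid | OC(=O)/C=C/C(=O)O | starting material
20 | ortho-quinone methide of 18 (ring B as 4-oxo-5-methylidene dienone) | Cc1cc(O)c(C=O)c2c1C(=O)OC1=C(O2)C3=C(C(=O)C1=C)C(=O)OC3O | intermediate
21 | (2E)-4-[(11-formyl-1,4,10-trihydroxy-8-methyl-3,7-dioxo-1,3-dihydro-7H-isobenzofuro[4,5-b][1,4]benzodioxepin-5-yl)methoxy]-4-oxobut-2-enoic acid (both lactol epimers) | Cc1cc(O)c(C=O)c2c1C(=O)Oc1c(COC(=O)/C=C/C(=O)O)c(O)c3c(c1O2)C(O)OC3=O | intermediate
22 | N,N-dimethyl-1-phenylethylamine (one enantiomer; the SMILES of 22 and 23 omit its configuration) | CC(N(C)C)c1ccccc1 | starting material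
23 | N,N-dimethyl-1-phenylethylammonium salt of 24 (fumarate carboxylate, (R)-lactol) | Cc1cc(O)c(C=O)c2c1C(=O)Oc1c(COC(=O)/C=C/C(=O)[O-])c(O)c3c(c1O2)[C@H](O)OC3=O.CC([NH+](C)C)c1ccccc1 | intermediate
24 | (2E)-4-{[(1R)-11-formyl-1,4,10-trihydroxy-8-methyl-3,7-dioxo-1,3-dihydro-7H-isobenzofuro[4,5-b][1,4]benzodioxepin-5-yl]methoxy}-4-oxobut-2-enoic acid (salazinic acid hydrogen fumarate at the benzylic CH2O, (R) at the lactol carbon) | Cc1cc(O)c(C=O)c2c1C(=O)Oc1c(COC(=O)/C=C/C(=O)O)c(O)c3c(c1O2)[C@H](O)OC3=O | target

**Step count and risks**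

Total steps: 9. Longest linear sequence: 8 (steps 1, 2, 4, 5, 6, 7, 8, 9 from 3,5-difluorotoluene; 7 from methyl 2,4,5-trimethoxybenzoate).

The three steps most likely to fail:

Step 4 is an untested combination: the hydrazone may reduce the quinone instead of adding, and the hindered SNAr may be slow or pick the wrong phenol. The fallback sets out from 9. Irradiation (350 nm) of 9 with benzophenone in degassed 1,3-dioxolane/MeCN generates the nucleophilic 1,3-dioxolan-2-yl radical, a formyl-radical equivalent, which adds at the same quinone carbon to give the dioxolane hydroquinone F1. SNAr with 7 (K2CO3, DMF, 55 °C) gives the dioxolane diaryl ether F2, and hydroxymethylation as in the main route gives the hydroxymethyl dioxolane diaryl ether F3. BBr3 followed by aqueous acid, which also opens the acetal and passes through the bromomethyl lactol F4, comes back to the route at 16.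

Step 8 may give oligomers, acylation at the lactol, or an unfavourable equilibrium with water. The fallback sets out from 18. 4 M HCl in 1,4-dioxane at 0 °C converts the ortho-hydroxybenzylic alcohol into the benzylic chloride F5 (any chloride formed at the lactol reverts on aqueous work-up). Displacement with preformed tetrabutylammonium hydrogen fumarate in MeCN at 0 → 23 °C comes back to the route at 21.

Step 9 depends on a salt that crystallises well, and on one diastereomeric salt being distinctly less soluble; neither can be predicted. The fallback sets out from 21. It is a direct resolution by preparative chiral supercritical-fluid chromatography on an immobilised amylose carbamate phase (CO2/MeCN with 0.1% formic acid, 5 °C). The (S)-epimer fraction is re-equilibrated with a trace of tertiary amine and re-injected, and the (R)-fraction is 24, where the fallback comes back to the route. It makes no new compound (entry F0).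

**Further compounds**

F1 | step 4 | methyl 2-(1,3-dioxolan-2-yl)-3,6-dihydroxy-4-methoxybenzoate | COC(=O)c1c(O)cc(OC)c(O)c1C1OCCO1
F2 | step 4 | methyl 3-[2-(tert-butoxycarbonyl)-6-formyl-5-methoxy-3-methylphenoxy]-2-(1,3-dioxolan-2-yl)-6-hydroxy-4-methoxybenzoate | COC(=O)c1c(O)cc(OC)c(Oc2c(C=O)c(OC)cc(C)c2C(=O)OC(C)(C)C)c1C1OCCO1
F3 | step 4 | methyl 3-[2-(tert-butoxycarbonyl)-6-formyl-5-methoxy-3-methylphenoxy]-2-(1,3-dioxolan-2-yl)-6-hydroxy-5-(hydroxymethyl)-4-methoxybenzoate | COC(=O)c1c(O)c(CO)c(OC)c(Oc2c(C=O)c(OC)cc(C)c2C(=O)OC(C)(C)C)c1C1OCCO1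
F4 | step 4 | 2-{[6-(bromomethyl)-3,5,7-trihydroxy-1-oxo-1,3-dihydro-2-benzofuran-4-yl]oxy}-3-formyl-4-hydroxy-6-methylbenzoic acid | Cc1cc(O)c(C=O)c(Oc2c(O)c(CBr)c(O)c3C(=O)OC(O)c23)c1C(=O)O
F5 | step 8 | 5-(chloromethyl)-1,4,10-trihydroxy-8-methyl-3,7-dioxo-1,3-dihydro-7H-isobenzofuro[4,5-b][1,4]benzodioxepin-11-carbaldehyde | Cc1cc(O)c(C=O)c2c1C(=O)Oc1c(CCl)c(O)c3c(c1O2)C(O)OC3=O
F0 | step 9 | none | none
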